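- The time of reading comes first for me: in the epsilon run target reads 20.5% at 20.0 min but 12.8% at 40.0 min, so one number says little until I know when it was taken.

| flask | starting material | reagent | remark | time |
|---|---|---|---|---|
| epsilon | 13 mM | 22 mM | run made earlier |  |
| eta | 30 mM | 22 mM | run made earlier |  |
| theta | 20 mM | 11 mM | run made earlier |  |
| flask | 20 mM | 22.0 mM |  | 1.5 h |

| run | time / min | target / % | starting material / % |
|---|---|---|---|
| epsilon | 3.00 | 0 | 100.4 |
| epsilon | 8.00 | 1.1 | 98.6 |
| epsilon | 20.0 | 20.5 | 31.1 |
| epsilon | 40.0 | 12.8 | 2.4 |
| epsilon | 90.0 | 12.4 | 0 |
| eta | 3.00 | 1.6 | 99.1 |
| eta | 8.00 | 22.2 | 55.3 |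
| eta | 20.0 | 18.2 | 22.9 |
| eta | 40.0 | 16.5 | 19.0 |
| eta | 90.0 | 16.1 | 18.6 |
| theta | 3.00 | 0 | 100.2 |
| theta | 8.00 | 0 | 99.7 |
| theta | 20.0 | 10.2 | 75.3 |
| theta | 40.0 | 14.2 | 38.8 |
| theta | 90.0 | 13.7 | 37.5 |

(standard deviation of a reading: 0.5 percentage points)

- a reading or a percentage of target counts all its forms, free or not
- a reading of starting material is of its free form alone

* when, up to 1.5 h, the flask holds most target
* the amount of target, in percent of the starting material charged, at that time
* the first time at which target reaches 12%, in the same percent

- In the first instants of the epsilon run I see hardly any change: at 8.00 min starting material reads 98.6% and target 1.1%.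
- In the middle of the epsilon run starting material falls to 31.1% by 20.0 min, and target makes up 29.8% of what has reacted.
- At the end of the epsilon run, at 90.0 min, starting material reads 0%, and target makes up 12.4% of what has reacted, a reading with a scatter of 0.5 percentage points. I call this the end share: target as a part of the reacted starting material once starting material reads zero. It is less than the share in the middle of the epsilon run, which I treat as a passing value. I take the end share as the mark of thermodynamic control.
- The flask resembles the epsilon run, since its reagent exceeds its starting material. The eta and theta runs are charged the other way and stop with starting material at 18.6% and 37.5%.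
- So I reckon that the flask falls towards 12.4%. The level of 12% lies just 0.4 points below that, so I look for the first crossing on the rise.
- The forecast gives a peak of 23% at 0.19 h and 12% at 0.15 h. After the peak it says target “then drops to a plateau of about 13–15%”, where my own reckoning gives 12.4%, so the two differ.

    starting material + reagent → target + released group (k = 0.00643 /M/min)
    starting material + reagent + released group → target + 2 released group (k = 1710 /M²/min)
    target ⇌ isomer of the product (K = 6.90, k = 1.06 /min)
    crystals ⇌ released group, rate k4*(cs4 - [released group]) while solid is left; crystals form when [released group] > cs4 (solubility = 10.0 mM, k = 11.6 /min)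
    starting material + target ⇌ idle adduct, settled at all times (K = 180 /M)

- The flask holds most target at 0.227 h, later than the forecast, with 24.4% there, and it reaches 12% at 0.161 h. At the best time starting material stands at 35.6% and isomer of the product at 26.4%. At 1.50 h starting material stands at 1.06%, so the end share gives 12.3% of target, and the flask holds 12.9%.
- A neighbour flask charged with 55 mM of reagent ends with starting material at 0%, so the end share gives 12.4% of target there. Computed, that neighbour flask ends at 12.7%, after a best of 37.3%.

The readings come from a simulation with made-up constants, and the scatter is random.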